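Everything rests on the C6–C8 bond (ring C1 carbonyl to C6 quaternary carbon; side chain C7 carbinol, C8 CHMe). The feature exploited is the 1,4-relationship of the C1 carbonyl and the C4 methoxy oxygen on the cyclohexenone ring: the ring is brought in as symmetrical 4,4-dimethoxycyclohexa-2,5-dienone, in which C6 is an electrophilic β-carbon, C1 is masked as the ketal and the C4 carbonyl later becomes the methoxy stereocentre. In one operation the key step adds the RAMP azaenolate of 3,4-dimethoxypropiophenone to this dienone: it forms C6–C8, desymmetrises the ring and fixes C8. Its precursors are a chiral ketone hydrazone and a quinone monoketal; allylation of C6 comes last.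

Key step: step 2

Remark: locants are those of the target throughout; 1, 2 and 4 are taken as commercial, and the hydrazone C=N geometry is left unspecified because it is immaterial.

Step 1
Reactants: 1 1-(3,4-dimethoxyphenyl)propan-1-one; 2 (R)-1-amino-2-(methoxymethyl)pyrrolidine (RAMP)
Product: 3 (2R)-N-[1-(3,4-dimethoxyphenyl)propylidene]-2-(methoxymethyl)pyrrolidin-1-amine
Conditions: cat. TsOH, cyclohexane, reflux, Dean–Stark
Reagents that add atoms: none
Why: Acid-catalysed hydrazone formation with azeotropic removal of water installs the auxiliary that controls C8 in step 2 and masks C7 as a C=N group inert to the hydride and base of steps 3 and 4.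

Step 2
Reactants: 3 (2R)-N-[1-(3,4-dimethoxyphenyl)propylidene]-2-(methoxymethyl)pyrrolidin-1-amine; 4 4,4-dimethoxycyclohexa-2,5-dien-1-one
Product: 6 (5S)-5-[(2R)-1-(3,4-dimethoxyphenyl)-1-{[(2R)-2-(methoxymethyl)pyrrolidin-1-yl]imino}propan-2-yl]-4,4-dimethoxycyclohex-2-en-1-one, via lithium azaenolate 5 (not isolated)
Conditions: LDA, THF, 0 °C; then 4, THF, −100 → −78 °C; aq. NH4Cl
Reagents that add atoms: none
Why: Conjugate (Michael) addition: the lithium-chelated azaenolate 5 (E C=C, Z C–N) attacks one β-carbon of the cross-conjugated dienone 4, whose ketal carbon is the latent C1 ketone, so the future α-carbon C6 reacts as an electrophile and C6–C8 is formed while the second enone survives as the later C2=C3 unit. The closest known reaction types are the Enders SAMP/RAMP-hydrazone Michael addition and carbanion 1,4-additions to quinone monoketals. No ring is closed. C8 is set by the RAMP auxiliary, whose chelated methoxymethylpyrrolidine blocks one azaenolate face (the sense known from RAMP alkylations, here 8R); C6 should be set by a synclinal open transition state with the azaenolate C–H over the ketal and the methyl group anti to the enone, and it is set again in step 8 in any case. The step needs 1,4- over 1,2-selectivity and one face at C8; the soft, hindered and reversibly adding azaenolate, the absence of enolisable protons in 4 and the equivalence of its two enone arms should secure this.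

Step 3
Reactants: 6 (5S)-5-[(2R)-1-(3,4-dimethoxyphenyl)-1-{[(2R)-2-(methoxymethyl)pyrrolidin-1-yl]imino}propan-2-yl]-4,4-dimethoxycyclohex-2-en-1-one
Product: 7 (1S,5S)-5-[(2R)-1-(3,4-dimethoxyphenyl)-1-{[(2R)-2-(methoxymethyl)pyrrolidin-1-yl]imino}propan-2-yl]-4,4-dimethoxycyclohex-2-en-1-ol
Conditions: RuCl(p-cymene)[(S,S)-TsDPEN] (cat.), HCO2Na, H2O/CH2Cl2, Bu4NCl (cat.), rt
Reagents that add atoms: none
Why: Noyori asymmetric transfer hydrogenation of the 4,4-dialkoxycyclohexenone carbonyl should give the (4S)-allylic alcohol under catalyst control (alkenyl as the π-substituent), the same face the substrate prefers (hydroxyl cis to the C6 substituent), so that any C6 epimer also converges; the hydrazone and ketal are inert to neutral formate.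

Step 4
Reactants: 7 (1S,5S)-5-[(2R)-1-(3,4-dimethoxyphenyl)-1-{[(2R)-2-(methoxymethyl)pyrrolidin-1-yl]imino}propan-2-yl]-4,4-dimethoxycyclohex-2-en-1-ol
Product: 8 (2R)-N-{(2R)-1-(3,4-dimethoxyphenyl)-2-[(1S,5S)-2,2,5-trimethoxycyclohex-3-en-1-yl]propylidene}-2-(methoxymethyl)pyrrolidin-1-amine
Conditions: NaH, MeI, THF, 0 °C → rt
Reagents that add atoms: iodomethane CI
Why: Williamson etherification of the sodium alkoxide installs the C4 methoxy group without touching a stereocentre; C7 is still a hydrazone, so there is neither a second hydroxyl nor an enolisable ketone.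

Step 5
Reactants: 8 (2R)-N-{(2R)-1-(3,4-dimethoxyphenyl)-2-[(1S,5S)-2,2,5-trimethoxycyclohex-3-en-1-yl]propylidene}-2-(methoxymethyl)pyrrolidin-1-amine
Product: 9 (2R)-1-(3,4-dimethoxyphenyl)-2-[(1S,5S)-2,2,5-trimethoxycyclohex-3-en-1-yl]propan-1-one
Conditions: CuCl2·2H2O, THF / pH 7 phosphate buffer, rt
Reagents that add atoms: water O
Why: Copper(II)-assisted hydrolysis of the N,N-dialkylhydrazone at neutral pH should release the aryl ketone without epimerising C8 and without hydrolysing the acid-labile allylic dimethyl ketal.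

Step 6
Reactants: 9 (2R)-1-(3,4-dimethoxyphenyl)-2-[(1S,5S)-2,2,5-trimethoxycyclohex-3-en-1-yl]propan-1-one
Product: 10 (1S,2R)-1-(3,4-dimethoxyphenyl)-2-[(1S,5S)-2,2,5-trimethoxycyclohex-3-en-1-yl]propan-1-ol
Conditions: Me-CBS (0.2 equiv, the enantiomer that gives 7S), catecholborane, toluene, −40 °C; aq. NaOH work-up
Reagents that add atoms: none
Why: Corey–Bakshi–Shibata reduction with the oxazaborolidine of the appropriate hand should deliver hydride to the face giving the (7S)-carbinol (aryl as the large group); reagent control is needed because Felkin–Anh substrate control would favour the C7 epimer, and C1 is still protected as the ketal.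

Step 7
Reactants: 10 (1S,2R)-1-(3,4-dimethoxyphenyl)-2-[(1S,5S)-2,2,5-trimethoxycyclohex-3-en-1-yl]propan-1-ol
Product: 11 (4S,6S)-6-[(1S,2R)-1-(3,4-dimethoxyphenyl)-1-hydroxypropan-2-yl]-4-methoxycyclohex-2-en-1-one
Conditions: PPTS (cat.), acetone/H2O, rt
Reagents that add atoms: water O
Why: Mild acid-catalysed hydrolysis of the allylic dimethyl ketal unmasks the C1 enone under conditions too weak to ionise the electron-rich benzylic alcohol or to eliminate the C4 methoxy group.

Step 8
Reactants: 11 (4S,6S)-6-[(1S,2R)-1-(3,4-dimethoxyphenyl)-1-hydroxypropan-2-yl]-4-methoxycyclohex-2-en-1-one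
Product: 13 (4S,6S)-6-allyl-6-[(1S,2R)-1-(3,4-dimethoxyphenyl)-1-hydroxypropan-2-yl]-4-methoxycyclohex-2-en-1-one, via dilithium alkoxide-enolate 12 (not isolated)
Conditions: LDA (2.2 equiv), THF, −78 °C; DMPU, allyl bromide, −78 → −40 °C; aq. NH4Cl
Reagents that add atoms: allyl bromide C=CCBr
Why: Kinetic α′-deprotonation of the enone (after the alkoxide) and C-allylation of the enolate (enolate alkylation) creates the quaternary centre; allyl bromide should enter trans to the C4 methoxy group and, with C8–H eclipsing the enolate C–O bond (A(1,3) strain), anti to the C7 carbinol branch, both effects giving (6S).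

Compound list
1 | 1-(3,4-dimethoxyphenyl)propan-1-one | CCC(=O)c1ccc(OC)c(OC)c1 | starting material
2 | (R)-1-amino-2-(methoxymethyl)pyrrolidine (RAMP) | COC[C@H]1CCCN1N | starting material
3 | (2R)-N-[1-(3,4-dimethoxyphenyl)propylidene]-2-(methoxymethyl)pyrrolidin-1-amine | CCC(=NN1CCC[C@@H]1COC)c1ccc(OC)c(OC)c1 | intermediate
4 | 4,4-dimethoxycyclohexa-2,5-dien-1-one | COC1(OC)C=CC(=O)C=C1 | starting material
5 | lithium azaenolate of 3 (E C=C; not isolated) | C/C=C(\c1ccc(OC)c(OC)c1)N([Li])N1CCC[C@@H]1COC | intermediate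
6 | (5S)-5-[(2R)-1-(3,4-dimethoxyphenyl)-1-{[(2R)-2-(methoxymethyl)pyrrolidin-1-yl]imino}propan-2-yl]-4,4-dimethoxycyclohex-2-en-1-one | COC1(OC)C=CC(=O)C[C@H]1[C@@H](C)C(=NN1CCC[C@@H]1COC)c1ccc(OC)c(OC)c1 | intermediate
7 | (1S,5S)-5-[(2R)-1-(3,4-dimethoxyphenyl)-1-{[(2R)-2-(methoxymethyl)pyrrolidin-1-yl]imino}propan-2-yl]-4,4-dimethoxycyclohex-2-en-1-ol | COC1(OC)C=C[C@@H](O)C[C@H]1[C@@H](C)C(=NN1CCC[C@@H]1COC)c1ccc(OC)c(OC)c1 | intermediate
8 | (2R)-N-{(2R)-1-(3,4-dimethoxyphenyl)-2-[(1S,5S)-2,2,5-trimethoxycyclohex-3-en-1-yl]propylidene}-2-(methoxymethyl)pyrrolidin-1-amine | COC1(OC)C=C[C@@H](OC)C[C@H]1[C@@H](C)C(=NN1CCC[C@@H]1COC)c1ccc(OC)c(OC)c1 | intermediate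
9 | (2R)-1-(3,4-dimethoxyphenyl)-2-[(1S,5S)-2,2,5-trimethoxycyclohex-3-en-1-yl]propan-1-one | COC1(OC)C=C[C@@H](OC)C[C@H]1[C@@H](C)C(=O)c1ccc(OC)c(OC)c1 | intermediate
10 | (1S,2R)-1-(3,4-dimethoxyphenyl)-2-[(1S,5S)-2,2,5-trimethoxycyclohex-3-en-1-yl]propan-1-ol | COC1(OC)C=C[C@@H](OC)C[C@H]1[C@@H](C)[C@H](O)c1ccc(OC)c(OC)c1 | intermediate
11 | (4S,6S)-6-[(1S,2R)-1-(3,4-dimethoxyphenyl)-1-hydroxypropan-2-yl]-4-methoxycyclohex-2-en-1-one | O=C1C=C[C@@H](OC)C[C@H]1[C@@H](C)[C@H](O)c1ccc(OC)c(OC)c1 | intermediate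
12 | dilithium alkoxide-enolate of 11 (not isolated) | [Li]OC1=C([C@@H](C)[C@H](O[Li])c2ccc(OC)c(OC)c2)C[C@H](OC)C=C1 | intermediate
13 | (4S,6S)-6-allyl-6-[(1S,2R)-1-(3,4-dimethoxyphenyl)-1-hydroxypropan-2-yl]-4-methoxycyclohex-2-en-1-one | C=CC[C@@]1([C@@H](C)[C@H](O)c2ccc(OC)c(OC)c2)C[C@H](OC)C=CC1=O | target

Total step count: 8. Longest linear sequence: 8 steps (1 → 3 → 6 → 7 → 8 → 9 → 10 → 11 → 13).

Steps most likely to fail

Step 2 (key step). The azaenolate may add 1,2 to the dienone carbonyl instead of 1,4, or discriminate the two faces at C8 poorly. The fallback replaces the stoichiometric lithiated hydrazone by a soft, catalytically formed enamine and moves the aryl group to a Felkin–Anh-controlled Grignard addition. It sets out from 4: propanal is added under (S)-α,α-diphenylprolinol trimethylsilyl ether catalysis to give (2R)-2-[(1S)-2,2-dimethoxy-5-oxocyclohex-3-en-1-yl]propanal F1. 3,4-Dimethoxyphenylmagnesium bromide at −78 °C should then attack the aldehyde anti to the ring substituent to give the hydroxy enone (5S)-5-[(1S,2R)-1-(3,4-dimethoxyphenyl)-1-hydroxypropan-2-yl]-4,4-dimethoxycyclohex-2-en-1-one F2, with the C7 configuration of the target. Transfer hydrogenation as in step 3 gives the diol (1S,5S)-5-[(1S,2R)-1-(3,4-dimethoxyphenyl)-1-hydroxypropan-2-yl]-4,4-dimethoxycyclohex-2-en-1-ol F3. Its unhindered allylic hydroxyl is methylated selectively (Ag2O, MeI) in preference to the branched benzylic one, and the route is rejoined at 10.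

Step 6. The reagent must override the Felkin–Anh preference of the substrate, so hydride delivery may be poorly face-selective. The fallback uses substrate control followed by inversion. It sets out from 9: L-Selectride should give the Felkin–Anh alcohol (1R,2R)-1-(3,4-dimethoxyphenyl)-2-[(1S,5S)-2,2,5-trimethoxycyclohex-3-en-1-yl]propan-1-ol F4. A Mitsunobu reaction (4-nitrobenzoic acid, PPh3, DIAD) inverts C7 to give (1S,2R)-1-(3,4-dimethoxyphenyl)-2-[(1S,5S)-2,2,5-trimethoxycyclohex-3-en-1-yl]propyl 4-nitrobenzoate F5. Any ionisation of this electron-rich benzylic centre should be captured anti to the ring-bearing substituent and so converge on the same configuration. Methanolysis (K2CO3, MeOH) returns to the route at 10.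

Step 8. The lithium alkoxide may add to the C1 carbonyl and suppress enolisation, or O-allylation and γ-deprotonation with loss of methoxide may compete. The fallback protects the alcohol and forms the C–C bond under neutral palladium catalysis. It sets out from 10: TBSOTf/2,6-lutidine gives tert-butyl{(1S,2R)-1-(3,4-dimethoxyphenyl)-2-[(1S,5S)-2,2,5-trimethoxycyclohex-3-en-1-yl]propoxy}dimethylsilane F6. PPTS in aqueous acetone gives (4S,6S)-6-[(1S,2R)-1-{[tert-butyl(dimethyl)silyl]oxy}-1-(3,4-dimethoxyphenyl)propan-2-yl]-4-methoxycyclohex-2-en-1-one F7. KHMDS and allyl chloroformate give the allyl enol carbonate (4S)-2-[(1S,2R)-1-{[tert-butyl(dimethyl)silyl]oxy}-1-(3,4-dimethoxyphenyl)propan-2-yl]-4-methoxycyclohexa-1,5-dien-1-yl prop-2-en-1-yl carbonate F8. Tsuji decarboxylative allylation (Pd(PPh3)4, THF) should deliver the allyl group trans to the C4 methoxy group to give (4S,6S)-6-allyl-6-[(1S,2R)-1-{[tert-butyl(dimethyl)silyl]oxy}-1-(3,4-dimethoxyphenyl)propan-2-yl]-4-methoxycyclohex-2-en-1-one F9. TBAF returns to the route at 13.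

Further compounds
F1 | step 2 | (2R)-2-[(1S)-2,2-dimethoxy-5-oxocyclohex-3-en-1-yl]propanal | COC1(OC)C=CC(=O)C[C@H]1[C@@H](C)C=O
F2 | step 2 | (5S)-5-[(1S,2R)-1-(3,4-dimethoxyphenyl)-1-hydroxypropan-2-yl]-4,4-dimethoxycyclohex-2-en-1-one | COC1(OC)C=CC(=O)C[C@H]1[C@@H](C)[C@H](O)c1ccc(OC)c(OC)c1
F3 | step 2 | (1S,5S)-5-[(1S,2R)-1-(3,4-dimethoxyphenyl)-1-hydroxypropan-2-yl]-4,4-dimethoxycyclohex-2-en-1-ol | COC1(OC)C=C[C@@H](O)C[C@H]1[C@@H](C)[C@H](O)c1ccc(OC)c(OC)c1
F4 | step 6 | (1R,2R)-1-(3,4-dimethoxyphenyl)-2-[(1S,5S)-2,2,5-trimethoxycyclohex-3-en-1-yl]propan-1-ol | COC1(OC)C=C[C@@H](OC)C[C@H]1[C@@H](C)[C@@H](O)c1ccc(OC)c(OC)c1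
F5 | step 6 | (1S,2R)-1-(3,4-dimethoxyphenyl)-2-[(1S,5S)-2,2,5-trimethoxycyclohex-3-en-1-yl]propyl 4-nitrobenzoate | COC1(OC)C=C[C@@H](OC)C[C@H]1[C@@H](C)[C@H](OC(=O)c1ccc(cc1)[N+](=O)[O-])c1ccc(OC)c(OC)c1
F6 | step 8 | tert-butyl{(1S,2R)-1-(3,4-dimethoxyphenyl)-2-[(1S,5S)-2,2,5-trimethoxycyclohex-3-en-1-yl]propoxy}dimethylsilane | COC1(OC)C=C[C@@H](OC)C[C@H]1[C@@H](C)[C@H](O[Si](C)(C)C(C)(C)C)c1ccc(OC)c(OC)c1
F7 | step 8 | (4S,6S)-6-[(1S,2R)-1-{[tert-butyl(dimethyl)silyl]oxy}-1-(3,4-dimethoxyphenyl)propan-2-yl]-4-methoxycyclohex-2-en-1-one | O=C1C=C[C@@H](OC)C[C@H]1[C@@H](C)[C@H](O[Si](C)(C)C(C)(C)C)c1ccc(OC)c(OC)c1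
F8 | step 8 | (4S)-2-[(1S,2R)-1-{[tert-butyl(dimethyl)silyl]oxy}-1-(3,4-dimethoxyphenyl)propan-2-yl]-4-methoxycyclohexa-1,5-dien-1-yl prop-2-en-1-yl carbonate | C=CCOC(=O)OC1=C([C@@H](C)[C@H](O[Si](C)(C)C(C)(C)C)c2ccc(OC)c(OC)c2)C[C@H](OC)C=C1
F9 | step 8 | (4S,6S)-6-allyl-6-[(1S,2R)-1-{[tert-butyl(dimethyl)silyl]oxy}-1-(3,4-dimethoxyphenyl)propan-2-yl]-4-methoxycyclohex-2-en-1-one | C=CC[C@@]1([C@@H](C)[C@H](O[Si](C)(C)C(C)(C)C)c2ccc(OC)c(OC)c2)C[C@H](OC)C=CC1=O
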